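**Plan**

- Retrosynthesis: the three hydroxyls are first masked as methoxymethyl (MOM) ethers, then the bond from chromene C8 to the bridging methylene is cut. C8 is the only unsubstituted carbon of the benzene ring (ring A) and can carry bromine, and the methylene on C3 of the pyranone (ring C) can carry chlorine, so two electrophilic carbons are joined under nickel/zinc.
- Chromene half: the pyran ring (ring B) is cut at O1–C2 and C4–C4a back to an aryl 1,1-dimethylpropargyl ether of the brominated, bis-MOM-protected acylphloroglucinol; the isobutyryl group is cut from phloroglucinol (Friedel–Crafts).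
- Pyranone half: the C3–CH2 bond is cut to a 3-bromopyranone and a hydroxymethyl donor; the lactone C–O bond and the C5–C6 bond lead back to methyl 3-oxopentanoate and a propionyl amide.
- Forward order: ring A is bought; ring B closes in step 5 with bromine and both MOM groups already in place; ring C closes in step 7; the halves are joined in step 12 and unmasked in step 13.
- Stereochemistry: the target has no stereocentre. Only regiochemistry needs control, and it comes from the symmetry of phloroglucinol, from protecting the two hydroxyls beside the ketone before ring B closes, and from the single free ring carbon of each half.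

Key step: step 12

Remark: the pyranone is drawn throughout as its 4-hydroxy-2H-pyran-2-one tautomer and the β-dicarbonyl compounds as keto forms.

**Route**

Step 1
Reactants: 1 phloroglucinol; 2 2-methylpropanoyl chloride (isobutyryl chloride)
Product: 3 2-methyl-1-(2,4,6-trihydroxyphenyl)propan-1-one
Conditions: AlCl3 (3.5 equiv), PhNO2, 25 to 65 °C; ice/aq HCl
Reagents that add atoms: none
Why: Friedel–Crafts acylation of the threefold-symmetric triphenol, in which all ring carbons are equivalent and the first acyl group deactivates the ring towards a second acylation.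

Step 2
Reactants: 3 2-methyl-1-(2,4,6-trihydroxyphenyl)propan-1-one; 4 3-chloro-3-methylbut-1-yne
Product: 5 1-{2,6-dihydroxy-4-[(2-methylbut-3-yn-2-yl)oxy]phenyl}-2-methylpropan-1-one
Conditions: 4 (1.1 equiv), DBU (1.1 equiv), CuCl2 (1 mol %), MeCN, 0 °C
Reagents that add atoms: none
Why: Copper-catalysed propargylic etherification of a phenoxide with a tertiary propargylic chloride; one equivalent of base should ionize the 4-hydroxyl, which is para to the ketone, the most acidic and the least hindered, while the two hydroxyls beside the acyl group are shielded and one of them is chelated.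

Step 3
Reactants: 5 1-{2,6-dihydroxy-4-[(2-methylbut-3-yn-2-yl)oxy]phenyl}-2-methylpropan-1-one
Product: 6 1-{3-bromo-2,6-dihydroxy-4-[(2-methylbut-3-yn-2-yl)oxy]phenyl}-2-methylpropan-1-one
Conditions: NBS (1.0 equiv), CH2Cl2, −78 to −20 °C, dark
Reagents that add atoms: N-bromosuccinimide, O=C1CCC(=O)N1Br
Why: Electrophilic aromatic bromination of a phloroglucinol-type ring whose two free carbons are equivalent; one equivalent of reagent at low temperature should stop after the first substitution because bromine lowers the nucleophilicity of the ring, and no alkene is yet present to compete.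

Step 4
Reactants: 6 1-{3-bromo-2,6-dihydroxy-4-[(2-methylbut-3-yn-2-yl)oxy]phenyl}-2-methylpropan-1-one
Product: 7 1-{3-bromo-2,6-bis(methoxymethoxy)-4-[(2-methylbut-3-yn-2-yl)oxy]phenyl}-2-methylpropan-1-one
Conditions: NaH (2.2 equiv), MOMCl (2.6 equiv), DMF, 0 °C to rt
Reagents that add atoms: chloromethyl methyl ether, COCCl
Why: Williamson-type O-alkylation (MOM protection) of both sodium phenoxides, the strong base overcoming the hydrogen bond to the ketone; the phenols are far more acidic than the alkyne, which should stay untouched when the base is limited to about two equivalents.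

Step 5
Reactants: 7 1-{3-bromo-2,6-bis(methoxymethoxy)-4-[(2-methylbut-3-yn-2-yl)oxy]phenyl}-2-methylpropan-1-one
Product: 10 1-[8-bromo-5,7-bis(methoxymethoxy)-2,2-dimethyl-2H-chromen-6-yl]-2-methylpropan-1-one, via allenylphenol 8 (not isolated), via quinone methide 9 (not isolated)
Conditions: o-xylene, reflux (144 °C), argon
Reagents that add atoms: none
Why: Aromatic propargyl Claisen rearrangement to the one free ortho carbon and enolization give allenylphenol 8, a 1,5-hydrogen shift gives ortho-quinone methide 9 and oxa-6π electrocyclization closes the pyran ring; because the former ether oxygen is the only unprotected one the ring must close through it, which fixes the ketone at C6 and the bromine at C8.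

Step 6
Reactants: 11 methyl 3-oxopentanoate; 12 N-methoxy-N-methylpropanamide
Product: 14 methyl 4-methyl-3,5-dioxoheptanoate, via dilithium dianion 13 (not isolated)
Conditions: LiN(iPr)2 (2.2 equiv), THF, −78 to 0 °C; 12 (1.0 equiv), −78 to 0 °C; aq HCl
Reagents that add atoms: none
Why: Claisen-type γ-acylation of a β-keto ester dianion, which reacts at its more basic terminal carbanion (C4); the N-methoxy-N-methylamide (Weinreb amide) holds the adduct as a chelated tetrahedral lithium alkoxide until work-up, so no second addition occurs and the acidic product cannot quench unreacted dianion.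

Step 7
Reactants: 14 methyl 4-methyl-3,5-dioxoheptanoate
Product: 15 6-ethyl-4-hydroxy-5-methyl-2H-pyran-2-one
Conditions: DBU (1.2 equiv), PhMe, reflux; aq HCl
Reagents that add atoms: none
Why: Base-mediated lactonization of a 3,5-diketo ester, in which the C5 enolate oxygen attacks the methyl ester (6-exo-trig) and loss of methanol gives the 4-hydroxy-2-pyranone.

Step 8
Reactants: 15 6-ethyl-4-hydroxy-5-methyl-2H-pyran-2-one
Product: 16 3-bromo-6-ethyl-4-hydroxy-5-methyl-2H-pyran-2-one
Conditions: NBS (1.0 equiv), CH2Cl2, 0 °C to rt, dark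
Reagents that add atoms: N-bromosuccinimide, O=C1CCC(=O)N1Br
Why: Electrophilic bromination of the enol (a vinylogous acid) at C3, the only unsubstituted ring carbon and the nucleophilic carbon between the two oxygenated positions.

Step 9
Reactants: 16 3-bromo-6-ethyl-4-hydroxy-5-methyl-2H-pyran-2-one
Product: 17 3-bromo-6-ethyl-4-(methoxymethoxy)-5-methyl-2H-pyran-2-one
Conditions: MOMCl (1.5 equiv), iPr2NEt (2 equiv), CH2Cl2, 0 °C to rt
Reagents that add atoms: chloromethyl methyl ether, COCCl
Why: O-alkylation (MOM protection) of the acidic enol with a hard alkoxymethyl chloride, expected at the 4-oxygen so that the 2-pyranone form is kept.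

Step 10
Reactants: 17 3-bromo-6-ethyl-4-(methoxymethoxy)-5-methyl-2H-pyran-2-one; 18 (tributylstannyl)methanol
Product: 19 6-ethyl-3-(hydroxymethyl)-4-(methoxymethoxy)-5-methyl-2H-pyran-2-one
Conditions: 18 (1.3 equiv), Pd(PPh3)4 (5 mol %), 1,4-dioxane, 95 °C
Reagents that add atoms: none
Why: Stille coupling, in which zerovalent palladium inserts into the C3–Br bond activated by the adjacent lactone carbonyl and the oxygen-bearing methylene group is transferred from tin in preference to butyl.

Step 11
Reactants: 19 6-ethyl-3-(hydroxymethyl)-4-(methoxymethoxy)-5-methyl-2H-pyran-2-one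
Product: 21 3-(chloromethyl)-6-ethyl-4-(methoxymethoxy)-5-methyl-2H-pyran-2-one, via mesylate 20 (not isolated)
Conditions: MsCl (1.2 equiv), 2,4,6-collidine (1.5 equiv), LiCl (3 equiv), DMF, 0 °C
Reagents that add atoms: lithium chloride, [Li+].[Cl-]; methanesulfonyl chloride, CS(=O)(=O)Cl (its mesyl group stays only in intermediate 20)
Why: Mesylation followed by SN2 displacement with chloride at an unhindered allylic primary carbon under non-acidic conditions that spare the MOM acetal; the chloride should be used directly in the next step.

Step 12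
Reactants: 10 1-[8-bromo-5,7-bis(methoxymethoxy)-2,2-dimethyl-2H-chromen-6-yl]-2-methylpropan-1-one; 21 3-(chloromethyl)-6-ethyl-4-(methoxymethoxy)-5-methyl-2H-pyran-2-one
Product: 22 3-{[5,7-bis(methoxymethoxy)-2,2-dimethyl-6-(2-methylpropanoyl)-2H-chromen-8-yl]methyl}-6-ethyl-4-(methoxymethoxy)-5-methyl-2H-pyran-2-one
Conditions: NiBr2(MeOCH2CH2OMe) (10 mol %), 4,4'-di-tert-butyl-2,2'-bipyridine (10 mol %), Zn powder (2.5 equiv), DMA, 40 °C, argon; 21 (1.5 equiv) added over 4 h
Reagents that add atoms: none
Why: Zerovalent nickel carrying the bipyridine ligand inserts into the C8–Br bond of 10 to give an arylnickel bromide of divalent nickel, a monovalent nickel species abstracts chlorine from 21, the resulting pyranon-3-ylmethyl radical (allylic and conjugated with the lactone carbonyl) is captured by the arylnickel species, and the trivalent aryl(alkyl)nickel so formed eliminates reductively to make the C8–CH2 bond while zinc returns nickel to its low-valent states. The closest known reaction type is the nickel/bipyridine/zinc reductive cross-electrophile coupling of aryl bromides with benzylic chlorides to give diarylmethanes. No ring is closed and no stereocentre is formed. The step needs cross-coupling to beat homocoupling of either halide: the sp2 bromide is consumed by two-electron oxidative addition and the sp3 chloride by halogen-atom abstraction, so the two enter the cycle at different points, and slow addition of an excess of 21 keeps the radical concentration low. The two substituents flanking C8 are oxygen atoms (the ring oxygen and the 7-OMOM group), small and able to coordinate nickel, which should offset the di-ortho substitution, while the MOM acetals, the hindered twisted ketone, the lactone and the chromene alkene should be inert to zinc and low-valent nickel at 40 °C.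

Step 13
Reactants: 22 3-{[5,7-bis(methoxymethoxy)-2,2-dimethyl-6-(2-methylpropanoyl)-2H-chromen-8-yl]methyl}-6-ethyl-4-(methoxymethoxy)-5-methyl-2H-pyran-2-one
Product: 23 3-{[5,7-dihydroxy-2,2-dimethyl-6-(2-methylpropanoyl)-2H-chromen-8-yl]methyl}-6-ethyl-4-hydroxy-5-methyl-2H-pyran-2-one
Conditions: 3 M aq HCl, MeOH, 40 °C
Reagents that add atoms: none
Why: Acid-catalysed acetal exchange with methanol removes the two aryl MOM ethers and the enol MOM ether as dimethoxymethane; the 2,2-dimethylchromene alkene, the ketone and the lactone should tolerate dilute acid at this temperature.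

**Compound list**

1 | phloroglucinol (benzene-1,3,5-triol) | Oc1cc(O)cc(O)c1 | starting material
2 | 2-methylpropanoyl chloride | CC(C)C(=O)Cl | starting material
3 | 2-methyl-1-(2,4,6-trihydroxyphenyl)propan-1-one | CC(C)C(=O)c1c(O)cc(O)cc1O | intermediate
4 | 3-chloro-3-methylbut-1-yne | CC(C)(Cl)C#C | starting material
5 | 1-{2,6-dihydroxy-4-[(2-methylbut-3-yn-2-yl)oxy]phenyl}-2-methylpropan-1-one | CC(C)C(=O)c1c(O)cc(OC(C)(C)C#C)cc1O | intermediate
6 | 1-{3-bromo-2,6-dihydroxy-4-[(2-methylbut-3-yn-2-yl)oxy]phenyl}-2-methylpropan-1-one | CC(C)C(=O)c1c(O)cc(OC(C)(C)C#C)c(Br)c1O | intermediate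
7 | 1-{3-bromo-2,6-bis(methoxymethoxy)-4-[(2-methylbut-3-yn-2-yl)oxy]phenyl}-2-methylpropan-1-one | CC(C)C(=O)c1c(OCOC)cc(OC(C)(C)C#C)c(Br)c1OCOC | intermediate
8 | 1-[3-bromo-4-hydroxy-2,6-bis(methoxymethoxy)-5-(3-methylbuta-1,2-dien-1-yl)phenyl]-2-methylpropan-1-one (allenylphenol) | CC(C)C(=O)c1c(OCOC)c(C=C=C(C)C)c(O)c(Br)c1OCOC | intermediate
9 | (6Z)-2-bromo-3,5-bis(methoxymethoxy)-6-(3-methylbut-2-en-1-ylidene)-4-(2-methylpropanoyl)cyclohexa-2,4-dien-1-one (quinone methide) | O=C1C(Br)=C(OCOC)C(C(=O)C(C)C)=C(OCOC)/C1=C/C=C(C)C | intermediate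
10 | 1-[8-bromo-5,7-bis(methoxymethoxy)-2,2-dimethyl-2H-chromen-6-yl]-2-methylpropan-1-one | CC(C)C(=O)c1c(OCOC)c(Br)c2OC(C)(C)C=Cc2c1OCOC | intermediate
11 | methyl 3-oxopentanoate | CCC(=O)CC(=O)OC | starting material
12 | N-methoxy-N-methylpropanamide | CCC(=O)N(C)OC | starting material
13 | dilithium dianion of methyl 3-oxopentanoate (C2/C4 dianion) | [Li+].[Li+].C[CH-]C(=O)[CH-]C(=O)OC | intermediate
14 | methyl 4-methyl-3,5-dioxoheptanoate (racemic, enolizable at C4) | CCC(=O)C(C)C(=O)CC(=O)OC | intermediate
15 | 6-ethyl-4-hydroxy-5-methyl-2H-pyran-2-one | CCc1oc(=O)cc(O)c1C | intermediate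
16 | 3-bromo-6-ethyl-4-hydroxy-5-methyl-2H-pyran-2-one | CCc1oc(=O)c(Br)c(O)c1C | intermediate
17 | 3-bromo-6-ethyl-4-(methoxymethoxy)-5-methyl-2H-pyran-2-one | CCc1oc(=O)c(Br)c(OCOC)c1C | intermediate
18 | (tributylstannyl)methanol | CCCC[Sn](CCCC)(CCCC)CO | starting material
19 | 6-ethyl-3-(hydroxymethyl)-4-(methoxymethoxy)-5-methyl-2H-pyran-2-one | CCc1oc(=O)c(CO)c(OCOC)c1C | intermediate
20 | [6-ethyl-4-(methoxymethoxy)-5-methyl-2-oxo-2H-pyran-3-yl]methyl methanesulfonate | CCc1oc(=O)c(COS(C)(=O)=O)c(OCOC)c1C | intermediate
21 | 3-(chloromethyl)-6-ethyl-4-(methoxymethoxy)-5-methyl-2H-pyran-2-one | CCc1oc(=O)c(CCl)c(OCOC)c1C | intermediate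
22 | 3-{[5,7-bis(methoxymethoxy)-2,2-dimethyl-6-(2-methylpropanoyl)-2H-chromen-8-yl]methyl}-6-ethyl-4-(methoxymethoxy)-5-methyl-2H-pyran-2-one | CCc1oc(=O)c(Cc2c(OCOC)c(C(=O)C(C)C)c(OCOC)c3c2OC(C)(C)C=C3)c(OCOC)c1C | intermediate
23 | 3-{[5,7-dihydroxy-2,2-dimethyl-6-(2-methylpropanoyl)-2H-chromen-8-yl]methyl}-6-ethyl-4-hydroxy-5-methyl-2H-pyran-2-one | CCc1oc(=O)c(Cc2c(O)c(C(=O)C(C)C)c(O)c3c2OC(C)(C)C=C3)c(O)c1C | target

**Count**

Total step count: 13.
Longest linear sequence: 8 steps (steps 6 to 13, from methyl 3-oxopentanoate); the chromene arm has 5 steps and joins at step 12.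

**Steps most likely to fail**

Step 12. Oxidative addition at the di-ortho-substituted, electron-rich C8–Br bond may be slow, so that reductive dimerization of the chloride or hydrodebromination of the arene outruns the cross-coupling. The fallback sets out from 10 and 21 and comes back at 22. Magnesium insertion into 10 in the presence of LiCl and ZnCl2 (THF, rt) should give [5,7-bis(methoxymethoxy)-2,2-dimethyl-6-(2-methylpropanoyl)-2H-chromen-8-yl]zinc chloride F1. Negishi coupling of F1 with 21 under Pd(OAc)2 and 2-dicyclohexylphosphino-2',6'-dimethoxybiphenyl in THF should then give 22. The roles of nucleophile and electrophile are fixed here, so the dimerization path of the chloride is closed.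

Step 10. Transfer of the hydroxymethyl group from tin to palladium may be slow next to the 4-OMOM group, so that protodebromination or butyl transfer competes. The fallback sets out from 17 and comes back at 19. Bromine–magnesium exchange with iPrMgCl·LiCl (THF, −40 °C) should give [6-ethyl-4-(methoxymethoxy)-5-methyl-2-oxo-2H-pyran-3-yl]magnesium chloride F2. Formylation of F2 with DMF should give 6-ethyl-4-(methoxymethoxy)-5-methyl-2-oxo-2H-pyran-3-carbaldehyde F3. Luche reduction of F3 (NaBH4, CeCl3·7H2O, MeOH, −40 °C) should give 19. C3 acts here as the nucleophile towards a one-carbon electrophile, so no transmetalation from tin is needed.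

Step 2. Alkylation may not stop at one oxygen, or may take place at a hydroxyl beside the ketone or on a ring carbon. The fallback sets out from 3 and comes back at 10. Condensation of 3 with 3-methylbut-2-enal under ethylenediammonium diacetate catalysis (PhMe, reflux; Knoevenagel condensation then oxa-6π electrocyclization) should give 1-(5,7-dihydroxy-2,2-dimethyl-2H-chromen-6-yl)-2-methylpropan-1-one F4, which would have to be separated from the isomer closed through a hydroxyl beside the ketone. Bromination of F4 with NBS (CH2Cl2, −78 °C) at C8, its only free aromatic carbon, should give 1-(8-bromo-5,7-dihydroxy-2,2-dimethyl-2H-chromen-6-yl)-2-methylpropan-1-one F5. Treatment of F5 with NaH and MOMCl in DMF should give 10.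

**Further compounds**

F1 | step 12 | [5,7-bis(methoxymethoxy)-2,2-dimethyl-6-(2-methylpropanoyl)-2H-chromen-8-yl]zinc chloride | CC(C)C(=O)c1c(OCOC)c([Zn]Cl)c2OC(C)(C)C=Cc2c1OCOC
F2 | step 10 | [6-ethyl-4-(methoxymethoxy)-5-methyl-2-oxo-2H-pyran-3-yl]magnesium chloride | CCc1oc(=O)c([Mg]Cl)c(OCOC)c1C
F3 | step 10 | 6-ethyl-4-(methoxymethoxy)-5-methyl-2-oxo-2H-pyran-3-carbaldehyde | CCc1oc(=O)c(C=O)c(OCOC)c1C
F4 | step 2 | 1-(5,7-dihydroxy-2,2-dimethyl-2H-chromen-6-yl)-2-methylpropan-1-one | CC(C)C(=O)c1c(O)cc2OC(C)(C)C=Cc2c1O
F5 | step 2 | 1-(8-bromo-5,7-dihydroxy-2,2-dimethyl-2H-chromen-6-yl)-2-methylpropan-1-one | CC(C)C(=O)c1c(O)c(Br)c2OC(C)(C)C=Cc2c1O
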